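## Retrosynthetic overview

1. Target 15 ⇐ ketal hydrolysis and epoxide-directed iBu2AlH reduction of epoxy ketal 13 ⇐ catalyst-controlled nucleophilic epoxidation (both oxirane C–O bonds) of quinone monoketal 12 ⇐ PhI(OAc)2 dearomatisation of phenol 11.
2. Drimenyl arene 10 ⇐ radical removal of the C3 oxygen (cyclic thionocarbonate 8) ⇐ diol 7 ⇐ stereospecific epoxide-initiated cationic bicyclisation of epoxy alcohol 6.
3. 6 ⇐ Sharpless asymmetric epoxidation, the C–O bond formation that supplies all absolute stereochemistry of the decalin ⇐ (E)-allylic alcohol 5 ⇐ SeO2 hydroxylation of the terminal (E)-methyl of farnesylarene 4.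
4. 4 ⇐ ortho-C-farnesylation and pivaloylation of 4-methoxy-3-methylphenol 1 with (2E,6E)-farnesyl bromide 2.
5. Ring order: arene (bought) → ring A and ring B of the decalin together (step 4) → cyclohexadienone (step 7) → oxirane (step 8).

Assumption and convention: the SMILES defines the target; "14-hydroxydrim-7-en-11-yl" means [(1S,4aR,5R,8aR)-5-(hydroxymethyl)-2,5,8a-trimethyl-1,4,4a,5,6,7,8,8a-octahydronaphthalen-1-yl]methyl (drimane numbering, C11 = the CH2 link, C14 = the 4α-CH2OH); 1 and 2 are purchased.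

## Route

Step 1
Reactants: 1 4-methoxy-3-methylphenol; 2 (2E,6E)-farnesyl bromide
Product: 4 2-[(2E,6E)-farnesyl]-4-methoxy-5-methylphenyl pivalate, via free phenol 3 (not isolated)
Conditions: NaH (2.1 equiv), PhMe, 0 °C to rt; 2 (0.9 equiv), rt, 16 h; then PivCl (1.2 equiv), 0 °C to rt
Reagents that add atoms: pivaloyl chloride, CC(C)(C)C(=O)Cl
Why: Ortho-selective C-allylation of a sodium phenoxide in a non-polar solvent (the tight ion pair suppresses O-alkylation and the SN2 path keeps both (E)-olefins) occurs at the unhindered ortho carbon C6 rather than at C2 between OH and CH3, and in-flask O-acylation caps the phenol so that it cannot trap the C8 cation in step 4; no stereocentre is formed.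

Step 2
Reactants: 4 2-[(2E,6E)-farnesyl]-4-methoxy-5-methylphenyl pivalate
Product: 5 2-[(2E,6E,10E)-12-hydroxyfarnesyl]-4-methoxy-5-methylphenyl pivalate
Conditions: SeO2 (0.3 equiv), t-BuOOH (70% aq., 3 equiv), salicylic acid (0.1 equiv), CH2Cl2, 0 °C to rt, stopped at about 60% conversion, 4 recycled
Reagents that add atoms: tert-butyl hydroperoxide, CC(C)(C)OO (terminal oxygen source; SeO2 is the catalytic carrier)
Why: Catalytic SeO2 allylic oxidation (ene reaction then [2,3]-sigmatropic shift) attacks the terminal, most electron-rich and least hindered trisubstituted olefin and hydroxylates only its (E)-methyl group, which decides in advance that the equatorial 4α substituent of ring A carries the oxygen.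

Step 3
Reactants: 5 2-[(2E,6E,10E)-12-hydroxyfarnesyl]-4-methoxy-5-methylphenyl pivalate
Product: 6 2-[(2E,6E)-(10S,11S)-10,11-epoxy-12-hydroxyfarnesyl]-4-methoxy-5-methylphenyl pivalate
Conditions: Ti(OiPr)4 (10 mol %), L-(+)-diethyl tartrate (12 mol %), t-BuOOH (2 equiv, decane), 4 Å molecular sieves, CH2Cl2, −20 °C
Reagents that add atoms: tert-butyl hydroperoxide, CC(C)(C)OO
Why: Katsuki–Sharpless asymmetric epoxidation is directed by the allylic hydroxyl, so only the C10=C11 olefin reacts, and L-(+)-diethyl tartrate delivers oxygen to the face that gives the (2S,3S)-epoxy alcohol (about 95% ee expected for an (E)-2-methylalk-2-en-1-ol); these two C–O bonds are the only source of absolute configuration for the decalin.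

Step 4
Reactants: 6 2-[(2E,6E)-(10S,11S)-10,11-epoxy-12-hydroxyfarnesyl]-4-methoxy-5-methylphenyl pivalate
Product: 7 2-(3β,14-dihydroxydrim-7-en-11-yl)-4-methoxy-5-methylphenyl pivalate
Conditions: MeAlCl2 (3 equiv), CH2Cl2, −78 °C, 1 h; aq. potassium sodium tartrate
Reagents that add atoms: none
Why: Epoxide-initiated cationic polyene bicyclisation (Stork–Eschenmoser chair–chair cascade): the hydroxyl is held as its electron-poor Cl2Al alkoxide, C6 attacks the activated tertiary epoxide carbon C11 with inversion so that the (10S,11S)-epoxide and the (E)-olefin geometries become 3β-OH (3S), 4α-CH2OH (4R), 5α-H, 10β-CH3 and 9β-CH2Ar, and the C8 cation loses the axial C7 proton to give the Δ7 olefin.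

Step 5
Reactants: 7 2-(3β,14-dihydroxydrim-7-en-11-yl)-4-methoxy-5-methylphenyl pivalate
Product: 8 3,14-cyclic thionocarbonate of 7
Conditions: 1,1'-thiocarbonyldiimidazole (1.5 equiv), DMAP (0.1 equiv), PhMe, 80 °C
Reagents that add atoms: 1,1'-thiocarbonyldiimidazole, S=C(n1ccnc1)n1ccnc1
Why: Thiocarbonyl transfer to the gauche diequatorial 1,3-diol closes the six-membered cyclic thionocarbonate; no stereocentre changes.

Step 6
Reactants: 8 3,14-cyclic thionocarbonate of 7
Product: 10 2-(14-hydroxydrim-7-en-11-yl)-4-methoxy-5-methylphenyl pivalate, via stannyl thiocarbonate 9 (not isolated)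
Conditions: Bu3SnH (2 equiv), AIBN (0.2 equiv), PhMe, 110 °C; then KF, MeOH–H2O, rt
Reagents that add atoms: none
Why: Barton-type radical deoxygenation of a cyclic thionocarbonate: the tributyltin radical adds to sulfur, β-scission breaks the C3–O bond because it gives the secondary rather than the primary radical, hydrogen transfer from Bu3SnH turns C3 into CH2, and fluoride with water releases the C14 alcohol from the tin thiocarbonate.

Step 7
Reactants: 10 2-(14-hydroxydrim-7-en-11-yl)-4-methoxy-5-methylphenyl pivalate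
Product: 12 2-(14-hydroxydrim-7-en-11-yl)-4,4-dimethoxy-5-methylcyclohexa-2,5-dien-1-one, via free phenol 11 (not isolated)
Conditions: K2CO3 (0.2 equiv), MeOH, rt; then PhI(OAc)2 (1.1 equiv), 0 °C
Reagents that add atoms: methanol, CO
Why: Methanolysis frees the phenol and PhI(OAc)2 in methanol carries out the oxidative dearomatisation of the 4-methoxyphenol to the para-quinone monoketal, which places the ketone next to the carbon bearing the decalinylmethyl group and the ketal next to the methyl-bearing carbon; no stereocentre is formed.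

Step 8
Reactants: 12 2-(14-hydroxydrim-7-en-11-yl)-4,4-dimethoxy-5-methylcyclohexa-2,5-dien-1-one
Product: 13 (1R,6S)-1-(14-hydroxydrim-7-en-11-yl)-5,5-dimethoxy-4-methyl-7-oxabicyclo[4.1.0]hept-3-en-2-one
Conditions: (2S,6S)-2,6-di-tert-butyl-2,3,5,6-tetrahydro-1H-imidazo[1,2-a]imidazole (chiral bicyclic guanidine, 20 mol %), t-BuOOH (1.5 equiv, decane), PhMe, −40 °C
Reagents that add atoms: tert-butyl hydroperoxide, CC(C)(C)OO
Why: Proposed new method: catalyst-controlled Weitz–Scheffer epoxidation of a 2-alkyl para-quinone monoketal in which a C2-symmetric chiral bicyclic guanidine replaces the usual achiral amidine base; the guanidine deprotonates t-BuOOH, the guanidinium holds the peroxide anion with one N–H and the dienone carbonyl with the other, the peroxide adds to C3 (β-H) rather than to the methyl-bearing C5, and the bound enolate closes onto the proximal oxygen with loss of tert-butoxide, so both C–O bonds form on the face fixed by the catalyst to give the (1R,6S)-oxirane independently of the remote decalin; the closest known reactions are the DBU/t-BuOOH epoxidation of quinone monoketals, the cinchona phase-transfer epoxidation of 2-amido quinone monoketals and the guanidine–urea-catalysed epoxidation of 2-alkylnaphthoquinones.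

Step 9
Reactants: 13 (1R,6S)-1-(14-hydroxydrim-7-en-11-yl)-5,5-dimethoxy-4-methyl-7-oxabicyclo[4.1.0]hept-3-en-2-one
Product: 15 Epoxypholamin B, via hydroxy ketal 14 (not isolated)
Conditions: iBu2AlH (3 equiv), THF, −78 °C; aq. potassium sodium tartrate; then oxalic acid (0.2 equiv), THF–H2O, 0 °C
Reagents that add atoms: water, O
Why: 1,2-Reduction of the epoxy enone with iBu2AlH, in which aluminium bound to the oxirane oxygen delivers hydride to the carbonyl face syn to the epoxide (also the face left open by the decalinylmethyl group), puts the new hydroxyl trans to the oxirane oxygen (5R), and dilute oxalic acid then hydrolyses the allylic dimethyl ketal to the enone without opening the epoxide.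

## Compound list

1 | 4-methoxy-3-methylphenol | COc1ccc(O)cc1C | starting material
2 | (2E,6E)-farnesyl bromide, (2E,6E)-1-bromo-3,7,11-trimethyldodeca-2,6,10-triene | CC(C)=CCC/C(C)=C/CC/C(C)=C/CBr | starting material
3 | 4-methoxy-5-methyl-2-[(2E,6E)-3,7,11-trimethyldodeca-2,6,10-trien-1-yl]phenol | COc1cc(C/C=C(\C)CC/C=C(\C)CCC=C(C)C)c(O)cc1C | intermediate (not isolated)
4 | 4-methoxy-5-methyl-2-[(2E,6E)-3,7,11-trimethyldodeca-2,6,10-trien-1-yl]phenyl 2,2-dimethylpropanoate | COc1cc(C/C=C(\C)CC/C=C(\C)CCC=C(C)C)c(OC(=O)C(C)(C)C)cc1C | intermediate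
5 | 2-[(2E,6E,10E)-12-hydroxy-3,7,11-trimethyldodeca-2,6,10-trien-1-yl]-4-methoxy-5-methylphenyl 2,2-dimethylpropanoate | COc1cc(C/C=C(\C)CC/C=C(\C)CC/C=C(\C)CO)c(OC(=O)C(C)(C)C)cc1C | intermediate
6 | 2-{(2E,6E)-9-[(2S,3S)-3-(hydroxymethyl)-3-methyloxiran-2-yl]-3,7-dimethylnona-2,6-dien-1-yl}-4-methoxy-5-methylphenyl 2,2-dimethylpropanoate | COc1cc(C/C=C(\C)CC/C=C(\C)CC[C@@H]2O[C@@]2(C)CO)c(OC(=O)C(C)(C)C)cc1C | intermediate
7 | 2-{[(1S,4aR,5R,6S,8aR)-6-hydroxy-5-(hydroxymethyl)-2,5,8a-trimethyl-1,4,4a,5,6,7,8,8a-octahydronaphthalen-1-yl]methyl}-4-methoxy-5-methylphenyl 2,2-dimethylpropanoate (3β-OH, 4α-CH2OH, trans-decalin, Δ7) | COc1cc(C[C@H]2C(C)=CC[C@H]3[C@](C)(CO)[C@@H](O)CC[C@]23C)c(OC(=O)C(C)(C)C)cc1C | intermediate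
8 | cyclic thionocarbonate of 7 (six-membered 1,3-dioxane-2-thione spanning O3 and O14) | COc1cc(C[C@H]2C(C)=CC[C@H]3[C@]4(C)COC(=S)O[C@H]4CC[C@]23C)c(OC(=O)C(C)(C)C)cc1C | intermediate
9 | 14-O-[(tributylstannylsulfanyl)carbonyl] derivative of 10 | COc1cc(C[C@H]2C(C)=CC[C@H]3[C@](C)(COC(=O)S[Sn](CCCC)(CCCC)CCCC)CCC[C@]23C)c(OC(=O)C(C)(C)C)cc1C | intermediate (not isolated)
10 | 2-{[(1S,4aR,5R,8aR)-5-(hydroxymethyl)-2,5,8a-trimethyl-1,4,4a,5,6,7,8,8a-octahydronaphthalen-1-yl]methyl}-4-methoxy-5-methylphenyl 2,2-dimethylpropanoate | COc1cc(C[C@H]2C(C)=CC[C@H]3[C@](C)(CO)CCC[C@]23C)c(OC(=O)C(C)(C)C)cc1C | intermediate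
11 | 2-{[(1S,4aR,5R,8aR)-5-(hydroxymethyl)-2,5,8a-trimethyl-1,4,4a,5,6,7,8,8a-octahydronaphthalen-1-yl]methyl}-4-methoxy-5-methylphenol | COc1cc(C[C@H]2C(C)=CC[C@H]3[C@](C)(CO)CCC[C@]23C)c(O)cc1C | intermediate (not isolated)
12 | 2-{[(1S,4aR,5R,8aR)-5-(hydroxymethyl)-2,5,8a-trimethyl-1,4,4a,5,6,7,8,8a-octahydronaphthalen-1-yl]methyl}-4,4-dimethoxy-5-methylcyclohexa-2,5-dien-1-one | COC1(OC)C=C(C[C@H]2C(C)=CC[C@H]3[C@](C)(CO)CCC[C@]23C)C(=O)C=C1C | intermediate
13 | (1R,6S)-1-{[(1S,4aR,5R,8aR)-5-(hydroxymethyl)-2,5,8a-trimethyl-1,4,4a,5,6,7,8,8a-octahydronaphthalen-1-yl]methyl}-5,5-dimethoxy-4-methyl-7-oxabicyclo[4.1.0]hept-3-en-2-one | CC1=CC(=O)[C@]2(C[C@H]3C(C)=CC[C@H]4[C@](C)(CO)CCC[C@]34C)O[C@@H]2C1(OC)OC | intermediate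
14 | (1S,2R,6S)-1-{[(1S,4aR,5R,8aR)-5-(hydroxymethyl)-2,5,8a-trimethyl-1,4,4a,5,6,7,8,8a-octahydronaphthalen-1-yl]methyl}-5,5-dimethoxy-4-methyl-7-oxabicyclo[4.1.0]hept-3-en-2-ol (hydroxyl trans to the oxirane oxygen) | CC1=C[C@@H](O)[C@]2(C[C@H]3C(C)=CC[C@H]4[C@](C)(CO)CCC[C@]34C)O[C@@H]2C1(OC)OC | intermediate (not isolated)
15 | Epoxypholamin B, (1S,5R,6S)-5-hydroxy-6-{[(1S,4aR,5R,8aR)-5-(hydroxymethyl)-2,5,8a-trimethyl-1,4,4a,5,6,7,8,8a-octahydronaphthalen-1-yl]methyl}-3-methyl-7-oxabicyclo[4.1.0]hept-3-en-2-one | CC1=C[C@@H](O)[C@]2(C[C@H]3C(C)=CC[C@H]4[C@](C)(CO)CCC[C@]34C)O[C@@H]2C1=O | target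

## Step count and risks

Total steps: 9. Longest linear sequence: 9 steps (1 and 2 to 15).

The three steps most likely to fail:

**Step 4 (cationic bicyclisation of the free epoxy alcohol).** The cation next to the CH2O–Al group can be diverted by a 1,2-hydride shift (semipinacol or ketone by-products), and proton loss may give some exocyclic 8(12)- or tetrasubstituted olefin besides Δ7. The fallback sets out from 6 and comes back at 7, and replaces the cationic cascade by a radical one. Compound 6 is silylated (t-BuPh2SiCl, imidazole, CH2Cl2) to the tert-butyldiphenylsilyl ether F1. F1 is cyclised with Cp2TiCl (trivalent titanium, made in the flask from Cp2TiCl2 20 mol %, Mn dust, Me3SiCl and 2,4,6-collidine in THF). Homolytic opening of the epoxide gives the tertiary C11 radical, which cannot undergo hydride shifts. The C10 carbinol configuration is retained and steers the chair–chair cyclisation. The bulky silyloxymethyl group should take the equatorial position, though this selectivity is less secure than in the stereospecific cationic mode. The organotitanium terminates cleanly to the exocyclic alkene F2. F2 is isomerised to the endocyclic Δ7 alkene F3 with RhCl3·3H2O (5 mol %) in EtOH at 80 °C, and Bu4NF in THF removes the silyl group to give 7.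

**Step 8 (the new guanidine-catalysed epoxidation).** The catalyst may give low facial control against the substrate bias, or the wrong face. The sense must first be read off a model such as the 2-benzyl analogue of 12; the (2R,6R) antipode is equally available. The fallback uses known auxiliary control instead of catalyst control; it sets out from 12 and comes back at 15. Compound 12 is transketalised with (2R,4R)-pentane-2,4-diol (pyridinium p-toluenesulfonate, benzene, 50 °C, methanol removed) to the C2-symmetric spiro-dioxane dienone F4. If the model shows the opposite sense, the (2S,4S) diol is used. Diastereoselective Weitz–Scheffer epoxidation of F4 with Ph3COOH and KN(SiMe3)2 in THF at −78 °C gives epoxy ketal F5, and the diastereomers are separable at this stage. iBu2AlH reduction as in step 9 gives carbinol F6, and aqueous HF in MeCN at 0 °C removes the dioxane ketal to give 15.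

**Step 9 (facial selectivity of the ketone reduction).** If hydride attacks anti to the oxirane oxygen, the cis (syn) epoxy alcohol results. The fallback uses invertive substitution instead of direct reduction; it sets out from 13 and comes back at 14. Compound 13 is reduced under Luche conditions (NaBH4, CeCl3·7H2O, MeOH, −78 °C) to the syn epimer F7. Mitsunobu reaction of F7 (4-nitrobenzoic acid, PPh3, diisopropyl azodicarboxylate, 3 equiv each, THF, 0 °C) inverts the allylic carbinol and also acylates the neopentyl C14 hydroxyl with retention, giving bis(4-nitrobenzoate) F8. Inversion at this hindered carbinol may be slow. Methanolysis (K2CO3, MeOH) gives 14, which is hydrolysed with oxalic acid as in step 9.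

## Further compounds

F1 | step 4 | tert-butyldiphenylsilyl ether of 6 | COc1cc(C/C=C(\C)CC/C=C(\C)CC[C@@H]2O[C@@]2(C)CO[Si](c3ccccc3)(c3ccccc3)C(C)(C)C)c(OC(=O)C(C)(C)C)cc1C
F2 | step 4 | 2-[14-(tert-butyldiphenylsilyloxy)-3β-hydroxydrim-8(12)-en-11-yl]-4-methoxy-5-methylphenyl pivalate (exocyclic methylene) | COc1cc(C[C@H]2C(=C)CC[C@H]3[C@](C)(CO[Si](c4ccccc4)(c4ccccc4)C(C)(C)C)[C@@H](O)CC[C@]23C)c(OC(=O)C(C)(C)C)cc1C
F3 | step 4 | 14-O-tert-butyldiphenylsilyl ether of 7 (Δ7 olefin) | COc1cc(C[C@H]2C(C)=CC[C@H]3[C@](C)(CO[Si](c4ccccc4)(c4ccccc4)C(C)(C)C)[C@@H](O)CC[C@]23C)c(OC(=O)C(C)(C)C)cc1C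
F4 | step 8 | (2R,4R)-pentane-2,4-diyl ketal analogue of 12 (spiro-1,3-dioxane dienone) | CC1=CC(=O)C(C[C@H]2C(C)=CC[C@H]3[C@](C)(CO)CCC[C@]23C)=CC14O[C@H](C)C[C@@H](C)O4
F5 | step 8 | (2R,4R)-pentane-2,4-diyl ketal analogue of 13 | CC1=CC(=O)[C@]2(C[C@H]3C(C)=CC[C@H]4[C@](C)(CO)CCC[C@]34C)O[C@@H]2C15O[C@H](C)C[C@@H](C)O5
F6 | step 8 | (2R,4R)-pentane-2,4-diyl ketal analogue of 14 | CC1=C[C@@H](O)[C@]2(C[C@H]3C(C)=CC[C@H]4[C@](C)(CO)CCC[C@]34C)O[C@@H]2C15O[C@H](C)C[C@@H](C)O5
F7 | step 9 | C2 epimer of 14 (hydroxyl cis to the oxirane oxygen) | CC1=C[C@H](O)[C@]2(C[C@H]3C(C)=CC[C@H]4[C@](C)(CO)CCC[C@]34C)O[C@@H]2C1(OC)OC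
F8 | step 9 | bis(4-nitrobenzoate) of 14 | CC1=C[C@@H](OC(=O)c5ccc(cc5)[N+](=O)[O-])[C@]2(C[C@H]3C(C)=CC[C@H]4[C@](C)(COC(=O)c6ccc(cc6)[N+](=O)[O-])CCC[C@]34C)O[C@@H]2C1(OC)OC
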